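## Retrosynthetic overview
1. Last step: Markovnikov hydration of a methallyl side chain gives the tertiary alcohol.
2. Key disconnection: the O1–C2 bond of the chroman, broken together with the adjacent CH2–C6 bond. One enantioselective oxypalladation/coupling joins a homomethallyl phenol to a β-bromoenone, closes ring B and sets C2.
3. The phenol comes from 4-methoxy-2-methylphenol through a Mannich base, an o-quinone methide and methallyl Grignard addition.
4. The bromoenone comes from the cis-dimethylhydrindane-4,6-dione by C-methallylation and regioselective bromination. The dione comes from radical closure of ring C in a cyclopentenyl β-ketonitrile.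
5. The β-ketonitrile comes from 2,3-dimethylcyclopent-2-enone by CBS reduction and Johnson–Claisen rearrangement. Ring order: D (bought), then C, then B last; A is bought.

Assumption: both starting materials are catalogue compounds, and the route is written for the AntPhos enantiomer that gives the (2R) chroman; a test run shows which of the two commercial enantiomers this is.

## Route

Step 1
Reactants: 1 4-methoxy-2-methylphenol
Product: 2 2-[(dimethylamino)methyl]-4-methoxy-6-methylphenol
Conditions: aq Me2NH, aq CH2O, EtOH, 80 °C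
Reagents that add atoms: formaldehyde C=O; dimethylamine CNC
Why: Mannich aminomethylation of a phenol, in which the para position and one ortho position are blocked, so the iminium ion can attack only C6; no stereocentre is formed.

Step 2
Reactants: 2 2-[(dimethylamino)methyl]-4-methoxy-6-methylphenol
Product: 5 4-methoxy-2-methyl-6-(3-methylbut-3-en-1-yl)phenol, via ammonium iodide 3 (not isolated), via o-quinone methide 4 (not isolated)
Conditions: MeI, Et2O, rt, evaporate; 2-methylallylMgCl (3 equiv), THF, −78 °C to rt; cold 1 M HCl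
Reagents that add atoms: iodomethane CI; 2-methylallylmagnesium chloride CC(=C)C[Mg]Cl
Why: o-Quinone methide conjugate addition, in which the first equivalent of Grignard reagent deprotonates the phenol and expels NMe3, and the next adds 1,4 to the exocyclic CH2 with rearomatisation; no stereocentre is formed.

Step 3
Reactants: 6 2,3-dimethylcyclopent-2-en-1-one
Product: 7 (1S)-2,3-dimethylcyclopent-2-en-1-ol
Conditions: (R)-2-methyl-CBS-oxazaborolidine (10 mol %), BH3·SMe2, THF, −20 °C; MeOH, aq work-up
Reagents that add atoms: none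
Why: Corey–Bakshi–Shibata reduction, in which the catalyst-bound borane delivers hydride to the ketone face that keeps the bulky alkene arm away from the catalyst, setting C1 as (S) with clean 1,2-selectivity.

Step 4
Reactants: 7 (1S)-2,3-dimethylcyclopent-2-en-1-ol
Product: 9 ethyl 2-[(1S)-1,2-dimethylcyclopent-2-en-1-yl]acetate, via ketene acetal 8 (not isolated)
Conditions: MeC(OEt)3, EtCO2H (5 mol %), 140 °C, EtOH distilled off
Reagents that add atoms: triethyl orthoacetate CC(OCC)(OCC)OCC
Why: Johnson orthoester Claisen rearrangement, which is suprafacial across the ring, so the C–C bond forms on the face that carried the C–O bond and the (S) carbinol is traded for the (S) quaternary carbon (later C7a).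

Step 5
Reactants: 9 ethyl 2-[(1S)-1,2-dimethylcyclopent-2-en-1-yl]acetate
Product: 10 4-[(1S)-1,2-dimethylcyclopent-2-en-1-yl]-3-oxobutanenitrile
Conditions: MeCN, KOtBu (2.5 equiv), THF, rt; 1 M HCl
Reagents that add atoms: acetonitrile CC#N
Why: Claisen-type acylation of the acetonitrile anion, driven by deprotonation of the β-ketonitrile; the quaternary centre is untouched.

Step 6
Reactants: 10 4-[(1S)-1,2-dimethylcyclopent-2-en-1-yl]-3-oxobutanenitrile
Product: 12 (3aS,7aS)-3a,7a-dimethyltetrahydro-1H-indene-4,6(5H,7H)-dione, via enaminone 11 (not isolated)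
Conditions: Fe(acac)3 (30 mol %), PhSiH3, EtOH, 60 °C, N2, dilute; then 2 M HCl, THF, 60 °C
Reagents that add atoms: water O
Why: Metal-hydride hydrogen-atom-transfer (MHAT) alkene–nitrile radical cyclisation, in which H goes to the less substituted alkene carbon and the tertiary radical adds 6-exo to the nitrile carbon on the face that carries the tether, so the fusion is cis and C3a is set as (S); acid then hydrolyses 11.

Step 7
Reactants: 12 (3aS,7aS)-3a,7a-dimethyltetrahydro-1H-indene-4,6(5H,7H)-dione
Product: 13 (3aS,7aS)-6-hydroxy-3a,7a-dimethyl-5-(2-methylprop-2-en-1-yl)-1,2,3,3a,7,7a-hexahydro-4H-inden-4-one (drawn as the enol)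
Conditions: 2-methylallyl methyl carbonate (1.0 equiv), Pd(PPh3)4 (3 mol %), THF, 50 °C
Reagents that add atoms: 2-methylallyl methyl carbonate COC(=O)OCC(C)=C
Why: Tsuji–Trost allylation, in which the soft dione enolate attacks the π-methallyl complex at carbon (O-allylation is reversible under the catalyst) and the symmetric allyl termini leave no regiochemical issue; C5 is not a stereocentre in the enol.

Step 8
Reactants: 13 (3aS,7aS)-6-hydroxy-3a,7a-dimethyl-5-(2-methylprop-2-en-1-yl)-1,2,3,3a,7,7a-hexahydro-4H-inden-4-one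
Product: 14 (3aS,7aS)-6-bromo-3a,7a-dimethyl-5-(2-methylprop-2-en-1-yl)-1,2,3,3a,7,7a-hexahydro-4H-inden-4-one
Conditions: Ph3PBr2, Et3N, CH2Cl2, 0 °C to rt
Reagents that add atoms: dibromotriphenylphosphorane BrP(Br)(c1ccccc1)(c1ccccc1)c1ccccc1
Why: β-Diketone to β-bromoenone conversion through the enol phosphonium salt (addition–elimination), which occurs at C6 next to a CH2 and not at C4, which is shielded by the quaternary C3a; the amine buffer protects the methallyl group from HBr.

Step 9
Reactants: 5 4-methoxy-2-methyl-6-(3-methylbut-3-en-1-yl)phenol; 14 (3aS,7aS)-6-bromo-3a,7a-dimethyl-5-(2-methylprop-2-en-1-yl)-1,2,3,3a,7,7a-hexahydro-4H-inden-4-one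
Product: 15 (3aS,7aS)-6-{[(2R)-6-methoxy-2,8-dimethylchroman-2-yl]methyl}-3a,7a-dimethyl-5-(2-methylprop-2-en-1-yl)-1,2,3,3a,7,7a-hexahydro-4H-inden-4-one
Conditions: Pd2(dba)3 (2.5 mol %), AntPhos [P-chiral 4-(9-anthryl)-3-tert-butyl-2,3-dihydrobenzo[d][1,3]oxaphosphole] (10 mol %, whichever enantiomer delivers 15), Cs2CO3, toluene, 90 °C
Reagents that add atoms: none
Why: Proposed new method: enantioselective alkene aryloxy-alkenylation with a tetrasubstituted β-bromoenone as electrophile, in which zerovalent palladium inserts quickly into the activated C6–Br bond of 14, the caesium phenoxide of 5 replaces bromide on divalent palladium, the pendant 1,1-disubstituted alkene inserts syn into the Pd–O bond inside the pocket of the P-chiral monophosphine so that the O1–C2 bond and the (2R) centre form under catalyst control (the stereocentres of 14 are remote), and the resulting neopentyl-type alkylpalladium has no β-hydrogen and can only reductively eliminate with the alkenyl ligand to make the CH2–C6 bond; the hindered 2,6-disubstituted phenoxide, weak base and non-polar solvent hold back direct addition–elimination on 14; the closest known reaction type is palladium-catalysed alkene carboetherification of 2-(but-3-enyl)phenols with aryl bromides, which gives 2,2-disubstituted chromans enantioselectively but has not been shown with β-haloenones or with a chiral, fully substituted alkenyl partner.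

Step 10
Reactants: 15 (3aS,7aS)-6-{[(2R)-6-methoxy-2,8-dimethylchroman-2-yl]methyl}-3a,7a-dimethyl-5-(2-methylprop-2-en-1-yl)-1,2,3,3a,7,7a-hexahydro-4H-inden-4-one
Product: 16 (3aS,7aS)-5-(2-hydroxy-2-methylpropyl)-6-{[(2R)-6-methoxy-2,8-dimethylchroman-2-yl]methyl}-3a,7a-dimethyl-1,2,3,3a,7,7a-hexahydro-4H-inden-4-one (target)
Conditions: Co(acac)2 (20 mol %), PhSiH3, O2 (1 atm), THF, rt
Reagents that add atoms: dioxygen O=O
Why: Mukaiyama hydration (cobalt-hydride MHAT, then O2 capture and reduction), which is Markovnikov and touches only the electron-rich 1,1-disubstituted alkene, because the tetrasubstituted enone is inert; no stereocentre is formed or disturbed.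

## Compound list
1 | 4-methoxy-2-methylphenol | COc1ccc(O)c(C)c1 | starting material
2 | 2-[(dimethylamino)methyl]-4-methoxy-6-methylphenol | COc1cc(C)c(O)c(CN(C)C)c1 | intermediate
3 | (2-hydroxy-5-methoxy-3-methylbenzyl)trimethylammonium iodide | COc1cc(C)c(O)c(C[N+](C)(C)C)c1.[I-] | intermediate
4 | 4-methoxy-2-methyl-6-methylidenecyclohexa-2,4-dien-1-one | COC1=CC(=C)C(=O)C(C)=C1 | intermediate
5 | 4-methoxy-2-methyl-6-(3-methylbut-3-en-1-yl)phenol | COc1cc(C)c(O)c(CCC(C)=C)c1 | intermediate
6 | 2,3-dimethylcyclopent-2-en-1-one | CC1=C(C)C(=O)CC1 | starting material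
7 | (1S)-2,3-dimethylcyclopent-2-en-1-ol | O[C@H]1CCC(C)=C1C | intermediate
8 | (1S)-2,3-dimethylcyclopent-2-en-1-yl 1-ethoxyvinyl ether | C=C(OCC)O[C@H]1CCC(C)=C1C | intermediate
9 | ethyl 2-[(1S)-1,2-dimethylcyclopent-2-en-1-yl]acetate | CCOC(=O)C[C@]1(C)CCC=C1C | intermediate
10 | 4-[(1S)-1,2-dimethylcyclopent-2-en-1-yl]-3-oxobutanenitrile | N#CCC(=O)C[C@]1(C)CCC=C1C | intermediate
11 | (3aS,7aS)-7-amino-3a,7a-dimethyl-1,2,3,3a,4,7a-hexahydro-5H-inden-5-one | O=C1C=C(N)[C@@]2(C)CCC[C@@]2(C)C1 | intermediate
12 | (3aS,7aS)-3a,7a-dimethyltetrahydro-1H-indene-4,6(5H,7H)-dione (cis fusion, methyls syn) | O=C1CC(=O)[C@@]2(C)CCC[C@@]2(C)C1 | intermediate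
13 | (3aS,7aS)-6-hydroxy-3a,7a-dimethyl-5-(2-methylprop-2-en-1-yl)-1,2,3,3a,7,7a-hexahydro-4H-inden-4-one | OC1=C(CC(C)=C)C(=O)[C@@]2(C)CCC[C@@]2(C)C1 | intermediate
14 | (3aS,7aS)-6-bromo-3a,7a-dimethyl-5-(2-methylprop-2-en-1-yl)-1,2,3,3a,7,7a-hexahydro-4H-inden-4-one | BrC1=C(CC(C)=C)C(=O)[C@@]2(C)CCC[C@@]2(C)C1 | intermediate
15 | (3aS,7aS)-6-{[(2R)-6-methoxy-2,8-dimethylchroman-2-yl]methyl}-3a,7a-dimethyl-5-(2-methylprop-2-en-1-yl)-1,2,3,3a,7,7a-hexahydro-4H-inden-4-one | COc1cc(C)c2c(c1)CC[C@](C)(CC1=C(CC(C)=C)C(=O)[C@@]3(C)CCC[C@@]3(C)C1)O2 | intermediate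
16 | (3aS,7aS)-5-(2-hydroxy-2-methylpropyl)-6-{[(2R)-6-methoxy-2,8-dimethylchroman-2-yl]methyl}-3a,7a-dimethyl-1,2,3,3a,7,7a-hexahydro-4H-inden-4-one | COc1cc(C)c2c(c1)CC[C@](C)(CC1=C(CC(C)(C)O)C(=O)[C@@]3(C)CCC[C@@]3(C)C1)O2 | target

## Count and risks
Total steps: 10 (2 to reach 5, 6 to reach 14, 2 after the union). Longest linear sequence: 8 (steps 3 to 10, from 6 to 16).

**Step 9 (the new step).**
- It can fail by direct O-alkenylation of the phenoxide (addition–elimination or C–O reductive elimination), by Heck-type pathways, or by a poor ratio at C2.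
- The fallback uses known chemistry and makes the C–C bond first and the C–O bond second. It sets out from 5 and 14 and comes back at 15.
- Mizoroki–Heck coupling of 14 with the free phenol 5 is run under base-poor Jeffery conditions (Pd(OAc)2, Bu4NCl, NaHCO3, DMF, 80 °C). A DBU wash then brings the alkene isomers into conjugation and gives the dienone phenol F1.
- More DBU in warm toluene closes the chroman by reversible intramolecular oxa-1,6-conjugate addition. This gives 15 together with the C2 epimer F2.
- The two are separated by preparative HPLC, and F2 is returned to the DBU equilibration.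

**Step 6.**
- The 6-exo addition of a hindered tertiary radical to a nitrile next to a quaternary carbon may lose to simple alkene reduction, and the acidic β-ketonitrile may bind iron.
- The fallback closes ring C on a much better radical acceptor and installs the C4 oxygen afterwards. It sets out from 9 and comes back at 12.
- MeNH(OMe)·HCl with iPrMgCl gives the Weinreb amide F3, and vinylMgBr gives the vinyl ketone F4.
- Fe(acac)3/PhSiH3 in EtOH effects reductive olefin coupling, a 6-endo Giese closure on the enone terminus, and gives the cis-hydrindanone F5.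
- 2-Iodoxybenzoic acid in DMSO dehydrogenates the only side that has a β-hydrogen and gives the enone F6.
- H2O2/NaOH gives the epoxy ketone F7, and Pd(PPh3)4/dppe in hot toluene isomerises it to 12.

**Step 4.**
- Alcohol 7 ionises easily, so hot acid may cause elimination to the diene and erode the ee.
- The fallback is an acid-free ester-enolate rearrangement. It sets out from 7 and comes back at 9.
- Ac2O/pyridine gives the acetate F8, and LDA then TMSCl at −78 °C gives the silyl ketene acetal F9.
- Warming to 60 °C brings about the Ireland–Claisen rearrangement to the silyl ester F10.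
- Aqueous work-up gives the acid F11, and EtI/K2CO3 in DMF gives 9.

## Further compounds
F1 | step 9 | (3aS,7aS)-6-[(1E)-4-(2-hydroxy-5-methoxy-3-methylphenyl)-2-methylbut-1-en-1-yl]-3a,7a-dimethyl-5-(2-methylprop-2-en-1-yl)-1,2,3,3a,7,7a-hexahydro-4H-inden-4-one | COc1cc(C)c(O)c(CC/C(C)=C/C2=C(CC(C)=C)C(=O)[C@@]3(C)CCC[C@@]3(C)C2)c1
F2 | step 9 | (2S) epimer of 15 | COc1cc(C)c2c(c1)CC[C@@](C)(CC1=C(CC(C)=C)C(=O)[C@@]3(C)CCC[C@@]3(C)C1)O2
F3 | step 6 | 2-[(1S)-1,2-dimethylcyclopent-2-en-1-yl]-N-methoxy-N-methylacetamide | CON(C)C(=O)C[C@]1(C)CCC=C1C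
F4 | step 6 | 1-[(1S)-1,2-dimethylcyclopent-2-en-1-yl]but-3-en-2-one | C=CC(=O)C[C@]1(C)CCC=C1C
F5 | step 6 | (3aS,7aR)-3a,7a-dimethyloctahydro-5H-inden-5-one (cis fusion) | O=C1CC[C@@]2(C)CCC[C@@]2(C)C1
F6 | step 6 | (3aS,7aR)-3a,7a-dimethyl-1,2,3,3a,4,7a-hexahydro-5H-inden-5-one | O=C1C=C[C@@]2(C)CCC[C@@]2(C)C1
F7 | step 6 | 6,7-epoxide of F6, oxirane oxygen anti to the two angular methyl groups | O=C1[C@H]2O[C@H]2[C@@]3(C)CCC[C@@]3(C)C1
F8 | step 4 | (1S)-2,3-dimethylcyclopent-2-en-1-yl acetate | CC(=O)O[C@H]1CCC(C)=C1C
F9 | step 4 | (1S)-2,3-dimethylcyclopent-2-en-1-yl 1-(trimethylsilyloxy)vinyl ether | C=C(O[Si](C)(C)C)O[C@H]1CCC(C)=C1C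
F10 | step 4 | trimethylsilyl 2-[(1S)-1,2-dimethylcyclopent-2-en-1-yl]acetate | C[Si](C)(C)OC(=O)C[C@]1(C)CCC=C1C
F11 | step 4 | 2-[(1S)-1,2-dimethylcyclopent-2-en-1-yl]acetic acid | OC(=O)C[C@]1(C)CCC=C1C
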